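**Plan**

1. Retrosynthetic cuts, in order: the two MOM acetals and a blocking C2'–Br (helpers); the C4'–C4 bond of the pyran fused to ring B, opened to a 2-methylbut-3-yn-2-yl ether on O3'; O1–C2 and C3–OH of ring C; the chalcone Cα=Cβ bond; the O3'–C ether bond and the two aryl–prenyl bonds at C6 and C8.
2. Forward: rings A and B are bought as 2,4,6-trihydroxyacetophenone and 2-bromo-3-hydroxybenzaldehyde. Ring A is C-prenylated twice and masked, ring B is O-propargylated, the halves are joined by aldol condensation, ring C is closed oxidatively, and the pyran on ring B is closed last by a thermal pericyclic cascade. Bromine and the MOM groups are then removed.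
3. Enabling feature: in ring B, O3' is ortho to C4', so an alkyne unit on O3' holds its terminal carbon over C4' in a six-atom array (C4'=C3'–O–CMe2–C≡CH). A [3,3] shift makes C4'–C4, and the phenol released at O3' re-closes O–CMe2 through an ortho-quinone methide. Bromine on C2' shuts the only other ortho carbon.
4. Stereochemistry: the target has no stereocentre. Its one stereo-element, the cis C3=C4 alkene of the pyran, is fixed by the ring; the stereocentres of transient intermediates are erased in the same flask.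

Key step: step 6

Assumption: for an aryl propargyl ether whose meta substituent is an electron-poor sp2 carbon, the unassisted thermal rearrangement is expected to favour the flanked ortho carbon (here C2'), hence the blocking bromine.

**Step 1**
Reactants: 1 2,4,6-trihydroxyacetophenone; 2 prenyl bromide (1-bromo-3-methylbut-2-ene)
Product: 3 1-[2,4,6-trihydroxy-3,5-bis(3-methylbut-2-en-1-yl)phenyl]ethan-1-one
Conditions: 2 (2.2 equiv), 10% aq KOH, 0 °C to rt; then dil. HCl
Reagents that add atoms: none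
Why: Phenolate C-alkylation of an acylphloroglucinol, whose ambident anion in water reacts at the two equivalent ring carbons C3 and C5; mono- and O-alkylated material should be separable by chromatography.

**Step 2**
Reactants: 3 1-[2,4,6-trihydroxy-3,5-bis(3-methylbut-2-en-1-yl)phenyl]ethan-1-one
Product: 4 1-[2-hydroxy-4,6-bis(methoxymethoxy)-3,5-bis(3-methylbut-2-en-1-yl)phenyl]ethan-1-one
Conditions: MOMCl (2.3 equiv), K2CO3, acetone, 0 °C to rt
Reagents that add atoms: chloromethyl methyl ether, COCCl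
Why: Williamson-type O-alkylation in which the hydroxyl hydrogen-bonded to the acetyl carbonyl is the least nucleophilic and stays free, and the symmetry of 3 makes the two ortho hydroxyls equivalent, so one bis-acetal should result.

**Step 3**
Reactants: 5 2-bromo-3-hydroxybenzaldehyde; 6 3-chloro-3-methylbut-1-yne
Product: 7 2-bromo-3-[(2-methylbut-3-yn-2-yl)oxy]benzaldehyde
Conditions: 6 (1.5 equiv), K2CO3, KI (cat.), CuI (cat.), acetone, reflux
Reagents that add atoms: none
Why: Copper-assisted propargylic substitution of the tertiary chloride by the phenoxide, the standard entry to aryl 1,1-dimethylpropargyl ethers; the aldehyde and the aryl bromide are spectators.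

**Step 4**
Reactants: 4 1-[2-hydroxy-4,6-bis(methoxymethoxy)-3,5-bis(3-methylbut-2-en-1-yl)phenyl]ethan-1-one; 7 2-bromo-3-[(2-methylbut-3-yn-2-yl)oxy]benzaldehyde
Product: 9 (E)-3-{2-bromo-3-[(2-methylbut-3-yn-2-yl)oxy]phenyl}-1-[2-hydroxy-4,6-bis(methoxymethoxy)-3,5-bis(3-methylbut-2-en-1-yl)phenyl]prop-2-en-1-one, via aldol adduct 8 (not isolated)
Conditions: KOH, EtOH/H2O, rt
Reagents that add atoms: none
Why: Claisen–Schmidt condensation of a methyl ketone with a non-enolizable aldehyde, in which E1cB dehydration of the aldol adduct gives the thermodynamically favoured E-enone; acetals, alkyne and tertiary ether are stable to base.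

**Step 5**
Reactants: 9 (E)-3-{2-bromo-3-[(2-methylbut-3-yn-2-yl)oxy]phenyl}-1-[2-hydroxy-4,6-bis(methoxymethoxy)-3,5-bis(3-methylbut-2-en-1-yl)phenyl]prop-2-en-1-one
Product: 11 2-{2-bromo-3-[(2-methylbut-3-yn-2-yl)oxy]phenyl}-3-hydroxy-5,7-bis(methoxymethoxy)-6,8-bis(3-methylbut-2-en-1-yl)-4H-chromen-4-one, via trans-dihydroflavonol 10 (not isolated)
Conditions: 30% aq H2O2, NaOH, MeOH/THF, 0 °C to rt
Reagents that add atoms: hydrogen peroxide, OO
Why: Algar–Flynn–Oyamada oxidation, in which hydroperoxide oxygenates Cα while the 2'-phenoxide closes ring C at Cβ to the racemic trans-dihydroflavonol, whose two stereocentres are erased by dehydrogenation in the same flask; nucleophilic HOO− leaves the electron-rich prenyl alkenes and the alkyne alone.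

**Step 6**
Reactants: 11 2-{2-bromo-3-[(2-methylbut-3-yn-2-yl)oxy]phenyl}-3-hydroxy-5,7-bis(methoxymethoxy)-6,8-bis(3-methylbut-2-en-1-yl)-4H-chromen-4-one
Product: 15 2-(8-bromo-2,2-dimethyl-2H-chromen-7-yl)-3-hydroxy-5,7-bis(methoxymethoxy)-6,8-bis(3-methylbut-2-en-1-yl)-4H-chromen-4-one, via allenyl dienone 12 (not isolated), via 2-allenylphenol 13 (not isolated), via ortho-quinone methide 14 (not isolated)
Conditions: o-xylene (dilute), BHT (cat.), 145 °C, sealed tube, Ar, dark
Reagents that add atoms: none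
Why: On heating, the aryl 2-methylbut-3-yn-2-yl ether undergoes an aromatic propargyl Claisen [3,3] shift through a six-membered transition state that joins the terminal alkyne carbon to C4' and breaks O–CMe2 (dienone 12); enolization gives the 2-allenylphenol 13, a [1,5]-hydrogen shift from O–H to the central allene carbon gives the (Z)-ortho-quinone methide 14, and a thermally allowed disrotatory oxa-6π electrocyclization re-forms O–CMe2. The closest known reaction type is the thermal conversion of aryl 1,1-dimethylpropargyl ethers into 2,2-dimethyl-2H-chromenes, which the gem-dimethyl group accelerates. The one ring closed is the six-membered pyran on ring B: relative to 11 the net new ring bond is C4'–C4 (formally a 6-endo hydroarylation of the alkyne by C4'–H), made in the sigmatropic event, and the ring is finally sealed by the 6π electrocyclization of the 1-oxatriene. No stereocentre is created, because the sp3 C4' of 12 is erased on rearomatization and the ring alkene can only be cis. The step needs regioselectivity between the two carbons ortho to O3', and bromine on C2' secures it: a shift to C2' gives a dienone that cannot enolize and returns, while the shift to C4' is drained irreversibly by rearomatization. It also needs chemoselectivity over the two prenyl groups and the acetals, which have no thermal pathway here because the A-ring oxygens beside the prenyl groups are capped as MOM ethers.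

**Step 7**
Reactants: 15 2-(8-bromo-2,2-dimethyl-2H-chromen-7-yl)-3-hydroxy-5,7-bis(methoxymethoxy)-6,8-bis(3-methylbut-2-en-1-yl)-4H-chromen-4-one
Product: 16 2-(2,2-dimethyl-2H-chromen-7-yl)-3-hydroxy-5,7-bis(methoxymethoxy)-6,8-bis(3-methylbut-2-en-1-yl)-4H-chromen-4-one
Conditions: Pd(PPh3)4 (cat.), HCO2Na, DMF, 100 °C
Reagents that add atoms: none
Why: Palladium-catalysed formate hydrodehalogenation (oxidative addition of zerovalent palladium to Ar–Br, formate exchange, decarboxylation to Ar–Pd–H, reductive elimination), which uses no H2 and should therefore leave the prenyl and chromene alkenes untouched.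

**Step 8**
Reactants: 16 2-(2,2-dimethyl-2H-chromen-7-yl)-3-hydroxy-5,7-bis(methoxymethoxy)-6,8-bis(3-methylbut-2-en-1-yl)-4H-chromen-4-one
Product: 17 target
Conditions: 3 M HCl (cat. to 2 equiv), MeOH/THF, 40–50 °C, short reaction time
Reagents that add atoms: none
Why: Acid-catalysed acetal methanolysis of aryl MOM ethers, a deprotection with close precedent on prenylated polyphenols when kept mild and brief.

**Compound list**

1 | 2,4,6-trihydroxyacetophenone | CC(=O)c1c(O)cc(O)cc1O | starting material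
2 | prenyl bromide (1-bromo-3-methylbut-2-ene) | CC(C)=CCBr | starting material
3 | 1-[2,4,6-trihydroxy-3,5-bis(3-methylbut-2-en-1-yl)phenyl]ethan-1-one | CC(=O)c1c(O)c(CC=C(C)C)c(O)c(CC=C(C)C)c1O | intermediate
4 | 1-[2-hydroxy-4,6-bis(methoxymethoxy)-3,5-bis(3-methylbut-2-en-1-yl)phenyl]ethan-1-one | CC(=O)c1c(O)c(CC=C(C)C)c(OCOC)c(CC=C(C)C)c1OCOC | intermediate
5 | 2-bromo-3-hydroxybenzaldehyde | O=Cc1cccc(O)c1Br | starting material
6 | 3-chloro-3-methylbut-1-yne | C#CC(C)(C)Cl | starting material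
7 | 2-bromo-3-[(2-methylbut-3-yn-2-yl)oxy]benzaldehyde | O=Cc1cccc(OC(C)(C)C#C)c1Br | intermediate
8 | aldol adduct, racemic 3-{2-bromo-3-[(2-methylbut-3-yn-2-yl)oxy]phenyl}-3-hydroxy-1-[2-hydroxy-4,6-bis(methoxymethoxy)-3,5-bis(3-methylbut-2-en-1-yl)phenyl]propan-1-one (formed in the flask) | OC(CC(=O)c1c(O)c(CC=C(C)C)c(OCOC)c(CC=C(C)C)c1OCOC)c1cccc(OC(C)(C)C#C)c1Br | intermediate
9 | (E)-3-{2-bromo-3-[(2-methylbut-3-yn-2-yl)oxy]phenyl}-1-[2-hydroxy-4,6-bis(methoxymethoxy)-3,5-bis(3-methylbut-2-en-1-yl)phenyl]prop-2-en-1-one | O=C(/C=C/c1cccc(OC(C)(C)C#C)c1Br)c1c(O)c(CC=C(C)C)c(OCOC)c(CC=C(C)C)c1OCOC | intermediate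
10 | trans-dihydroflavonol, racemic (2R*,3R*)-2-{2-bromo-3-[(2-methylbut-3-yn-2-yl)oxy]phenyl}-3-hydroxy-5,7-bis(methoxymethoxy)-6,8-bis(3-methylbut-2-en-1-yl)chroman-4-one, one enantiomer drawn (formed in the flask) | C#CC(C)(C)Oc1cccc(c1Br)[C@@H]2[C@H](C(=O)c3c(OCOC)c(CC=C(C)C)c(OCOC)c(CC=C(C)C)c3O2)O | intermediate
11 | 2-{2-bromo-3-[(2-methylbut-3-yn-2-yl)oxy]phenyl}-3-hydroxy-5,7-bis(methoxymethoxy)-6,8-bis(3-methylbut-2-en-1-yl)-4H-chromen-4-one | CC(C)=CCc1c(OCOC)c(CC=C(C)C)c2oc(-c3cccc(OC(C)(C)C#C)c3Br)c(O)c(=O)c2c1OCOC | intermediate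
12 | allenyl dienone, racemic 2-[2-bromo-4-(3-methylbuta-1,2-dien-1-yl)-3-oxocyclohexa-1,5-dien-1-yl]-3-hydroxy-5,7-bis(methoxymethoxy)-6,8-bis(3-methylbut-2-en-1-yl)-4H-chromen-4-one (formed in the flask) | CC(C)=CCc1c(OCOC)c(CC=C(C)C)c2oc(C3=C(Br)C(=O)C(C=C=C(C)C)C=C3)c(O)c(=O)c2c1OCOC | intermediate
13 | 2-allenylphenol, 2-[2-bromo-3-hydroxy-4-(3-methylbuta-1,2-dien-1-yl)phenyl]-3-hydroxy-5,7-bis(methoxymethoxy)-6,8-bis(3-methylbut-2-en-1-yl)-4H-chromen-4-one (formed in the flask) | CC(C)=CCc1c(OCOC)c(CC=C(C)C)c2oc(-c3ccc(C=C=C(C)C)c(O)c3Br)c(O)c(=O)c2c1OCOC | intermediate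
14 | ortho-quinone methide, 2-[(4Z)-2-bromo-4-(3-methylbut-2-en-1-ylidene)-3-oxocyclohexa-1,5-dien-1-yl]-3-hydroxy-5,7-bis(methoxymethoxy)-6,8-bis(3-methylbut-2-en-1-yl)-4H-chromen-4-one (formed in the flask) | CC(C)=CCc1c(OCOC)c(CC=C(C)C)c2oc(C3=C(Br)C(=O)/C(=C\C=C(C)C)C=C3)c(O)c(=O)c2c1OCOC | intermediate
15 | 2-(8-bromo-2,2-dimethyl-2H-chromen-7-yl)-3-hydroxy-5,7-bis(methoxymethoxy)-6,8-bis(3-methylbut-2-en-1-yl)-4H-chromen-4-one | CC(C)=CCc1c(OCOC)c(CC=C(C)C)c2oc(-c3ccc4c(c3Br)OC(C)(C)C=C4)c(O)c(=O)c2c1OCOC | intermediate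
16 | 2-(2,2-dimethyl-2H-chromen-7-yl)-3-hydroxy-5,7-bis(methoxymethoxy)-6,8-bis(3-methylbut-2-en-1-yl)-4H-chromen-4-one | CC(C)=CCc1c(OCOC)c(CC=C(C)C)c2oc(-c3ccc4c(c3)OC(C)(C)C=C4)c(O)c(=O)c2c1OCOC | intermediate
17 | 2-(2,2-dimethyl-2H-chromen-7-yl)-3,5,7-trihydroxy-6,8-bis(3-methylbut-2-en-1-yl)-4H-chromen-4-one | CC(C)=CCc1c(O)c(CC=C(C)C)c2oc(-c3ccc4c(c3)OC(C)(C)C=C4)c(O)c(=O)c2c1O | target

**Step count and risks**

Total step count: 8. Longest linear sequence: 7 steps (steps 1, 2, 4, 5, 6, 7, 8 from compound 1).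

Steps most likely to fail:

Step 5. The risk is that, once the enone is oxygenated, the phenoxide closes in the 5-exo sense onto Cα (the aurone manifold, which a 6'-alkoxy group favours), or that dehydrogenation of the dihydroflavonol stalls. The fallback sets out from 9 and comes back at 11. The phenol is first added to the enone (NaOAc, EtOH, reflux; oxa-Michael) to give the racemic flavanone, 2-{2-bromo-3-[(2-methylbut-3-yn-2-yl)oxy]phenyl}-5,7-bis(methoxymethoxy)-6,8-bis(3-methylbut-2-en-1-yl)chroman-4-one F1, so that O1–C2 exists before any oxygen is introduced. The lithium enolate of F1 (LiN(SiMe3)2, THF, −78 °C) is hydroxylated with 2-(phenylsulfonyl)-3-phenyloxaziridine to the trans-dihydroflavonol 10, now isolated. Compound 10 is dehydrogenated with alkaline H2O2 (NaOH, MeOH, 0 °C) to 11.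

Step 6. The risk is a slow [3,3] shift on the crowded, electron-poor ring B, so that the flavonol degrades thermally first, or diversion of the 2-allenylphenol by attack of its oxygen on the allene (five-membered ring closure). The fallback moves the same cascade to the fragment; it sets out from 7 (with 4) and comes back at 15. Heating 7 (o-xylene, 145 °C) should lead through the allenyl dienone F2, the 2-allenylphenol F3 and the ortho-quinone methide F4 to 8-bromo-2,2-dimethyl-2H-chromene-7-carbaldehyde F5. F5 is condensed with 4 (KOH, EtOH/H2O, rt) through the aldol adduct F6 to the chalcone F7. Algar–Flynn–Oyamada oxidation of F7 (H2O2, NaOH, MeOH/THF) through the trans-dihydroflavonol F8 gives 15.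

Step 8. The risk is acid-promoted addition of the freed 5- and 7-hydroxyls to the neighbouring prenyl alkenes (chroman ring formation) or addition of solvent to the alkenes. The fallback sets out from 16 and comes back at 17. The acetals are cleaved by silyl transfer under buffered aprotic conditions (Me3SiOTf, 2,2'-bipyridyl, CH2Cl2, 0 °C) to give the tris(trimethylsilyl) ether F9. Hydrolysis of F9 on neutral aqueous work-up (H2O, THF, rt) gives 17.

**Further compounds**

F1 | step 5 | racemic 2-{2-bromo-3-[(2-methylbut-3-yn-2-yl)oxy]phenyl}-5,7-bis(methoxymethoxy)-6,8-bis(3-methylbut-2-en-1-yl)chroman-4-one | C#CC(C)(C)Oc1cccc(c1Br)C1CC(=O)c2c(OCOC)c(CC=C(C)C)c(OCOC)c(CC=C(C)C)c2O1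
F2 | step 6 | racemic 2-bromo-4-(3-methylbuta-1,2-dien-1-yl)-3-oxocyclohexa-1,5-diene-1-carbaldehyde | O=CC1=C(Br)C(=O)C(C=C=C(C)C)C=C1
F3 | step 6 | 2-bromo-3-hydroxy-4-(3-methylbuta-1,2-dien-1-yl)benzaldehyde | O=Cc1ccc(C=C=C(C)C)c(O)c1Br
F4 | step 6 | (4Z)-2-bromo-4-(3-methylbut-2-en-1-ylidene)-3-oxocyclohexa-1,5-diene-1-carbaldehyde | O=CC1=C(Br)C(=O)/C(=C\C=C(C)C)C=C1
F5 | step 6 | 8-bromo-2,2-dimethyl-2H-chromene-7-carbaldehyde | O=Cc1ccc2C=CC(C)(C)Oc2c1Br
F6 | step 6 | racemic 3-(8-bromo-2,2-dimethyl-2H-chromen-7-yl)-3-hydroxy-1-[2-hydroxy-4,6-bis(methoxymethoxy)-3,5-bis(3-methylbut-2-en-1-yl)phenyl]propan-1-one | OC(CC(=O)c1c(O)c(CC=C(C)C)c(OCOC)c(CC=C(C)C)c1OCOC)c1ccc2C=CC(C)(C)Oc2c1Br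
F7 | step 6 | (E)-3-(8-bromo-2,2-dimethyl-2H-chromen-7-yl)-1-[2-hydroxy-4,6-bis(methoxymethoxy)-3,5-bis(3-methylbut-2-en-1-yl)phenyl]prop-2-en-1-one | O=C(/C=C/c1ccc2C=CC(C)(C)Oc2c1Br)c1c(O)c(CC=C(C)C)c(OCOC)c(CC=C(C)C)c1OCOC
F8 | step 6 | racemic (2R*,3R*)-2-(8-bromo-2,2-dimethyl-2H-chromen-7-yl)-3-hydroxy-5,7-bis(methoxymethoxy)-6,8-bis(3-methylbut-2-en-1-yl)chroman-4-one, one enantiomer drawn | CC1(C)C=Cc2ccc(c(Br)c2O1)[C@@H]3[C@H](C(=O)c4c(OCOC)c(CC=C(C)C)c(OCOC)c(CC=C(C)C)c4O3)O
F9 | step 8 | 2-(2,2-dimethyl-2H-chromen-7-yl)-6,8-bis(3-methylbut-2-en-1-yl)-3,5,7-tris(trimethylsilyloxy)-4H-chromen-4-one | CC(C)=CCc1c(O[Si](C)(C)C)c(CC=C(C)C)c2oc(-c3ccc4c(c3)OC(C)(C)C=C4)c(O[Si](C)(C)C)c(=O)c2c1O[Si](C)(C)C
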